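**Plan**
The retrosynthesis first cuts the C3–O ester bond, then the C7=C8 alkene (Wittig), which gives a C30 polyenyl phosphonium salt from β-apo-8'-carotenal and a C10 ring A enal.
Ring A is a cyclohexene whose tetrasubstituted C5=C6 alkene is the dehydrated aldol of a C5 methyl ketone and a C6 methylene activated by the C7 aldehyde; opening it leaves C3 as an acyclic silyloxy carbinol between two CH2 groups.
That keto aldehyde is cut at C4–C5 (dithiane acyl anion) and at C1–C2 (prenyl nucleophile through its tertiary carbon), on either side of a three-carbon epoxide unit.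
Forward: the chain is assembled (C4–C5, then C1–C2) and adjusted, ring A is closed by the enamine aldol condensation (the only ring-forming step), the polyene is joined at C7=C8, and desilylation and oleoylation finish.
The single stereocentre C3 comes from (R)-epichlorohydrin and is never a reacting centre; the polyene and oleoyl geometries are bought in, and C7=C8 is E by thermodynamic control.

Key step: step 7

Remark: positions are given in carotenoid numbering (ring A C1–C6, chain from C7); the target is taken as the all-E (3R) isomer drawn, and all polyenes are handled under argon in dim light.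

**Route**

Step 1
Reactants: 1 2-methyl-1,3-dithiane; 2 (R)-epichlorohydrin
Product: 5 2-methyl-2-{[(2R)-oxiran-2-yl]methyl}-1,3-dithiane, via 2-lithio-2-methyl-1,3-dithiane 3 (not isolated), via lithium chlorohydrin alkoxide 4 (not isolated)
Conditions: n-BuLi, THF, −30 °C; then 2, −78 °C to rt
Reagents that add atoms: none
Why: Corey–Seebach umpolung, in which the lithiated dithiane opens the epoxide of 2 at its unsubstituted CH2 (SN2) rather than displacing chloride, and the β-chloro alkoxide then closes to the transposed epoxide by an intramolecular Williamson reaction, so the carbinol carbon is never touched and (R)-2 gives (R)-5.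

Step 2
Reactants: 5 2-methyl-2-{[(2R)-oxiran-2-yl]methyl}-1,3-dithiane; 6 prenyl chloride
Product: 8 (2S)-4,4-dimethyl-1-(2-methyl-1,3-dithian-2-yl)hex-5-en-2-ol, via prenylmagnesium chloride 7 (not isolated)
Conditions: 6, Mg turnings, THF, 0 °C; then 5, −20 °C to rt; aq NH4Cl
Reagents that add atoms: none
Why: Copper-free allylic Grignard reagents open terminal epoxides with allylic transposition (SE2′), so the tertiary carbon of the prenyl unit bonds to the epoxide CH2 and installs the C1 gem-dimethyl centre and the vinyl group at once, while the carbinol stereocentre is untouched.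

Step 3
Reactants: 8 (2S)-4,4-dimethyl-1-(2-methyl-1,3-dithian-2-yl)hex-5-en-2-ol
Product: 9 tert-butyl{[(2S)-4,4-dimethyl-1-(2-methyl-1,3-dithian-2-yl)hex-5-en-2-yl]oxy}dimethylsilane
Conditions: TBSCl, imidazole, DMF, rt
Reagents that add atoms: tert-butyldimethylsilyl chloride (TBSCl), CC(C)(C)[Si](C)(C)Cl
Why: Imidazole-promoted silylation of a secondary alcohol gives a silyl ether that should survive the later borane, peroxide, alkylative, oxidative, amine and ylide conditions and be cleaved by fluoride at the end.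

Step 4
Reactants: 9 tert-butyl{[(2S)-4,4-dimethyl-1-(2-methyl-1,3-dithian-2-yl)hex-5-en-2-yl]oxy}dimethylsilane
Product: 11 (5S)-5-(tert-butyldimethylsilyloxy)-3,3-dimethyl-6-(2-methyl-1,3-dithian-2-yl)hexan-1-ol, via B-alkyl-9-borabicyclo[3.3.1]nonane 10 (not isolated)
Conditions: 9-BBN, THF, 0 °C to rt; then aq NaOH, 30% H2O2, 0 °C
Reagents that add atoms: hydrogen peroxide, OO
Why: Brown hydroboration with the bulky 9-BBN places boron on the terminal carbon of the vinyl group next to the quaternary centre (anti-Markovnikov), and cold alkaline peroxide oxidises the C–B bond far faster than the thioacetal sulfur.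

Step 5
Reactants: 11 (5S)-5-(tert-butyldimethylsilyloxy)-3,3-dimethyl-6-(2-methyl-1,3-dithian-2-yl)hexan-1-ol
Product: 12 (4S)-4-(tert-butyldimethylsilyloxy)-8-hydroxy-6,6-dimethyloctan-2-one
Conditions: MeI, CaCO3, MeCN/H2O (4:1), 45 °C
Reagents that add atoms: water, O
Why: Alkylative thioacetal hydrolysis, in which S-methylation makes a sulfonium leaving group that water displaces, and the CaCO3 buffer keeps the medium neutral so that the β-silyloxy ketone neither eliminates nor loses silicon.

Step 6
Reactants: 12 (4S)-4-(tert-butyldimethylsilyloxy)-8-hydroxy-6,6-dimethyloctan-2-one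
Product: 13 (5S)-5-(tert-butyldimethylsilyloxy)-3,3-dimethyl-7-oxooctanal
Conditions: Dess–Martin periodinane, CH2Cl2, 0 °C to rt
Reagents that add atoms: none
Why: Dess–Martin oxidation converts the primary alcohol to the aldehyde under nearly neutral conditions without enolising the β-silyloxy ketone, and the keto aldehyde is used at once.

Step 7
Reactants: 13 (5S)-5-(tert-butyldimethylsilyloxy)-3,3-dimethyl-7-oxooctanal
Product: 17 (4R)-4-(tert-butyldimethylsilyloxy)-2,6,6-trimethylcyclohex-1-ene-1-carbaldehyde, via enamine 14 (not isolated), via aldol iminium acetate 15 (not isolated), via conjugated iminium acetate 16 (not isolated)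
Conditions: pyrrolidine (20 mol %), AcOH (20 mol %), toluene (dilute), 0 °C to rt
Reagents that add atoms: none
Why: Pyrrolidine condenses faster with the aldehyde than with the methyl ketone, so the C6=C7 enamine 14 forms and its C6 carbon attacks the acid-activated C5 ketone to give the aldol iminium 15, which loses water through the hydroxy enamine to the conjugated iminium 16 and is hydrolysed by the released water to the enal, freeing the amine again. The closest known reaction type is the amine-salt-catalysed intramolecular aldol condensation of 1,7-keto aldehydes to 2-methylcyclohex-1-ene-1-carbaldehydes. Ring A closes in the 6-(enolexo)-exo-trig mode, helped by the Thorpe–Ingold effect of the C1 gem-dimethyl group. No stereocentre is created, since both new sp3 centres of 15 vanish on dehydration, and C3 is a spectator whose descriptor changes from S to R only because ring formation reverses the priorities of its two CH2 neighbours. The step needs enamine formation at the aldehyde to beat enolisation of the ketone toward C4, which would close the isomeric acetylcyclohexene or expel the C3 silyloxy group; the weakly acidic amine buffer, the low temperature, the poor silyloxy leaving group and the fact that C6 is the only enolisable position of the aldehyde secure this.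

Step 8
Reactants: 18 β-apo-8'-carotenal
Product: 19 β-apo-8'-carotenol [(2E,4E,6E,8E,10E,12E,14E,16E)-2,6,11,15-tetramethyl-17-(2,6,6-trimethylcyclohex-1-en-1-yl)heptadeca-2,4,6,8,10,12,14,16-octaen-1-ol]
Conditions: NaBH4, MeOH/THF, 0 °C, dark
Reagents that add atoms: none
Why: Borohydride 1,2-reduction of a conjugated polyenal is fast at 0 °C and leaves the polyene and its geometry untouched.

Step 9
Reactants: 19 β-apo-8'-carotenol
Product: 20 (all-E)-β-apo-8'-carotenyl(triphenyl)phosphonium bromide
Conditions: PPh3·HBr, MeOH/CH2Cl2, 0 °C to rt, dark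
Reagents that add atoms: triphenylphosphine hydrobromide, [Br-].[PH+](c1ccccc1)(c1ccccc1)c1ccccc1
Why: Allylic polyene alcohols ionise readily under HBr, and triphenylphosphine captures the delocalised cation at the terminal carbon to give the fully conjugated salt (SN1-type phosphonium salt formation, as used for retinyl and C15 Wittig salts).

Step 10
Reactants: 20 (all-E)-β-apo-8'-carotenyl(triphenyl)phosphonium bromide; 17 (4R)-4-(tert-butyldimethylsilyloxy)-2,6,6-trimethylcyclohex-1-ene-1-carbaldehyde
Product: 22 (3R)-3-(tert-butyldimethylsilyloxy)-β,β-carotene (all-E), via C30 phosphorus ylide 21 (not isolated)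
Conditions: 20, NaN(SiMe3)2, THF, −78 to 0 °C; then 17, −78 °C to rt; then heptane, 80 °C, dark
Reagents that add atoms: none
Why: Wittig olefination, in which the preformed, strongly delocalised ylide should add to the hindered enal at low temperature faster than it deprotonates it, and the new C7=C8 bond should equilibrate to E on heating because the 7Z isomer clashes with the ring methyl groups.

Step 11
Reactants: 22 (3R)-3-(tert-butyldimethylsilyloxy)-β,β-carotene
Product: 23 (3R)-β-cryptoxanthin [(3R)-β,β-caroten-3-ol, all-E]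
Conditions: Bu4NF, THF, 0 °C to rt, dark, argon
Reagents that add atoms: none
Why: Fluoride-driven desilylation cleaves only the Si–O bond, so C3 keeps its configuration and the polyene is not isomerised when light and air are excluded.

Step 12
Reactants: 23 (3R)-β-cryptoxanthin; 24 oleoyl chloride
Product: 25 (3R)-β-cryptoxanthin oleate [(3R)-β,β-caroten-3-yl (9Z)-octadec-9-enoate]
Conditions: pyridine, DMAP (cat.), CH2Cl2, 0 °C to rt, dark, argon
Reagents that add atoms: none
Why: DMAP-catalysed acylation of the secondary C3 alcohol by the acid chloride (nucleophilic acyl substitution) does not break the C3–O bond, so the configuration is retained, and the Z alkene of the oleoyl group is unaffected.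

**Compound list**
1 | 2-methyl-1,3-dithiane | CC1SCCCS1 | starting material
2 | (R)-epichlorohydrin [(2R)-2-(chloromethyl)oxirane] | ClC[C@H]1CO1 | starting material
3 | 2-lithio-2-methyl-1,3-dithiane | [Li]C1(C)SCCCS1 | intermediate
4 | lithium (2R)-1-chloro-3-(2-methyl-1,3-dithian-2-yl)propan-2-olate | CC1(C[C@@H]([O-])CCl)SCCCS1.[Li+] | intermediate
5 | 2-methyl-2-{[(2R)-oxiran-2-yl]methyl}-1,3-dithiane | CC1(C[C@@H]2CO2)SCCCS1 | intermediate
6 | prenyl chloride (1-chloro-3-methylbut-2-ene) | CC(C)=CCCl | starting material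
7 | prenylmagnesium chloride | CC(C)=CC[Mg]Cl | intermediate
8 | (2S)-4,4-dimethyl-1-(2-methyl-1,3-dithian-2-yl)hex-5-en-2-ol | CC1(C[C@@H](O)CC(C)(C)C=C)SCCCS1 | intermediate
9 | tert-butyl{[(2S)-4,4-dimethyl-1-(2-methyl-1,3-dithian-2-yl)hex-5-en-2-yl]oxy}dimethylsilane | CC1(C[C@@H](O[Si](C)(C)C(C)(C)C)CC(C)(C)C=C)SCCCS1 | intermediate
10 | 9-[(5S)-5-(tert-butyldimethylsilyloxy)-3,3-dimethyl-6-(2-methyl-1,3-dithian-2-yl)hexyl]-9-borabicyclo[3.3.1]nonane | CC1(C[C@@H](O[Si](C)(C)C(C)(C)C)CC(C)(C)CCB2C3CCCC2CCC3)SCCCS1 | intermediate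
11 | (5S)-5-(tert-butyldimethylsilyloxy)-3,3-dimethyl-6-(2-methyl-1,3-dithian-2-yl)hexan-1-ol | CC1(C[C@@H](O[Si](C)(C)C(C)(C)C)CC(C)(C)CCO)SCCCS1 | intermediate
12 | (4S)-4-(tert-butyldimethylsilyloxy)-8-hydroxy-6,6-dimethyloctan-2-one | CC(=O)C[C@@H](O[Si](C)(C)C(C)(C)C)CC(C)(C)CCO | intermediate
13 | (5S)-5-(tert-butyldimethylsilyloxy)-3,3-dimethyl-7-oxooctanal | CC(=O)C[C@@H](O[Si](C)(C)C(C)(C)C)CC(C)(C)CC=O | intermediate
14 | (4S,7E)-4-(tert-butyldimethylsilyloxy)-6,6-dimethyl-8-(pyrrolidin-1-yl)oct-7-en-2-one | CC(=O)C[C@@H](O[Si](C)(C)C(C)(C)C)CC(C)(C)/C=C/N1CCCC1 | intermediate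
15 | 1-{[(4S)-4-(tert-butyldimethylsilyloxy)-2-hydroxy-2,6,6-trimethylcyclohexyl]methylidene}pyrrolidin-1-ium acetate (epimers at the two new ring carbons) | CC(C)(C)[Si](C)(C)O[C@@H]1CC(C)(O)C(C=[N+]2CCCC2)C(C)(C)C1.CC(=O)[O-] | intermediate
16 | 1-{[(4R)-4-(tert-butyldimethylsilyloxy)-2,6,6-trimethylcyclohex-1-en-1-yl]methylidene}pyrrolidin-1-ium acetate | CC(C)(C)[Si](C)(C)O[C@@H]1CC(C)=C(C=[N+]2CCCC2)C(C)(C)C1.CC(=O)[O-] | intermediate
17 | (4R)-4-(tert-butyldimethylsilyloxy)-2,6,6-trimethylcyclohex-1-ene-1-carbaldehyde | CC(C)(C)[Si](C)(C)O[C@@H]1CC(C)=C(C=O)C(C)(C)C1 | intermediate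
18 | β-apo-8'-carotenal (all-E) | O=C/C(C)=C/C=C/C(C)=C/C=C/C=C(C)/C=C/C=C(C)/C=C/C1=C(C)CCCC1(C)C | starting material
19 | β-apo-8'-carotenol (all-E) | OC/C(C)=C/C=C/C(C)=C/C=C/C=C(C)/C=C/C=C(C)/C=C/C1=C(C)CCCC1(C)C | intermediate
20 | (all-E)-β-apo-8'-carotenyl(triphenyl)phosphonium bromide | [Br-].c1ccccc1[P+](c1ccccc1)(c1ccccc1)C/C(C)=C/C=C/C(C)=C/C=C/C=C(C)/C=C/C=C(C)/C=C/C1=C(C)CCCC1(C)C | intermediate
21 | (all-E)-β-apo-8'-carotenylidene(triphenyl)phosphorane | c1ccccc1P(c1ccccc1)(c1ccccc1)=C/C(C)=C/C=C/C(C)=C/C=C/C=C(C)/C=C/C=C(C)/C=C/C1=C(C)CCCC1(C)C | intermediate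
22 | (3R)-3-(tert-butyldimethylsilyloxy)-β,β-carotene (all-E) | CC(C)(C)[Si](C)(C)O[C@@H]1CC(C)=C(/C=C/C(C)=C/C=C/C(C)=C/C=C/C=C(C)/C=C/C=C(C)/C=C/C2=C(C)CCCC2(C)C)C(C)(C)C1 | intermediate
23 | (3R)-β-cryptoxanthin (all-E) | O[C@@H]1CC(C)=C(/C=C/C(C)=C/C=C/C(C)=C/C=C/C=C(C)/C=C/C=C(C)/C=C/C2=C(C)CCCC2(C)C)C(C)(C)C1 | intermediate
24 | oleoyl chloride [(9Z)-octadec-9-enoyl chloride] | CCCCCCCC/C=C\CCCCCCCC(Cl)=O | starting material
25 | (3R)-β-cryptoxanthin oleate (CNP0152321.1) | CCCCCCCC/C=C\CCCCCCCC(=O)O[C@@H]1CC(C)=C(/C=C/C(C)=C/C=C/C(C)=C/C=C/C=C(C)/C=C/C=C(C)/C=C/C2=C(C)CCCC2(C)C)C(C)(C)C1 | target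

**Step count and risks**
Total steps: 12. Longest linear sequence: 10 (steps 1–7, then 10–12); steps 8 and 9 form the two-step C30 branch.

Steps most likely to fail:

1. Step 7 (ring closure). The amine may enolise the ketone toward C4 instead of forming the aldehyde enamine. The silyloxy group may be lost by β-elimination before closure, or by vinylogous elimination from the product dienamine. Formation of the crowded C5–C6 bond may be too slow. The fallback is a directed, Lewis-acid-mediated Mukaiyama aldol in which the aldehyde enol is fixed before the ketone exists. It sets out from alcohol 11. Parikh–Doering oxidation (SO3·pyridine, DMSO, i-Pr2NEt, CH2Cl2, 0 °C) should give (5S)-5-(tert-butyldimethylsilyloxy)-3,3-dimethyl-6-(2-methyl-1,3-dithian-2-yl)hexanal F1. Soft enolisation (TBSOTf, Et3N, CH2Cl2, 0 °C) should give its tert-butyldimethylsilyl enol ether F2, of which either alkene isomer serves. Alkylative dithiane hydrolysis (MeI, CaCO3, aqueous MeCN) should then unmask the methyl ketone to give (4S)-4,8-bis(tert-butyldimethylsilyloxy)-6,6-dimethyloct-7-en-2-one F3. BF3·OEt2 in CH2Cl2 at −78 °C should close ring A to (4S)-4-(tert-butyldimethylsilyloxy)-2-hydroxy-2,6,6-trimethylcyclohexane-1-carbaldehyde F4. Acid-catalysed dehydration (pyridinium p-toluenesulfonate, toluene, 60 °C) returns to the route at aldehyde 17.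

2. Step 10 (Wittig). The ylide may act as a base toward the enal (γ-deprotonation followed by loss of the C3 silyloxy group), addition to the hindered conjugated aldehyde may be slow, and Z to E equilibration may be incomplete. The fallback reverses the polarity by a Julia–Kocienski olefination, so the ring carries the carbanion and cannot eliminate. It sets out from aldehyde 17. Reduction (NaBH4, MeOH, 0 °C) should give [(4R)-4-(tert-butyldimethylsilyloxy)-2,6,6-trimethylcyclohex-1-en-1-yl]methanol F5. Mitsunobu thioetherification with 2-mercaptobenzothiazole (PPh3, diisopropyl azodicarboxylate, THF) should give the benzothiazolyl sulfide F6. Oxidation with (NH4)6Mo7O24·4H2O and H2O2 in EtOH should give the benzothiazolyl sulfone F7. Deprotonation with NaN(SiMe3)2 in THF at −78 °C, addition of commercial β-apo-8'-carotenal 18 and thermal equilibration in heptane return to the route at silyl ether 22; steps 8 and 9 are then not needed.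

3. Step 2 (epoxide opening). The prenyl reagent may attack through its primary carbon to give the linear isomer, or chloride from the magnesium salts may open the epoxide to a chlorohydrin. The fallback builds the quaternary carbon from a carboxylate dianion. It sets out from epoxide 5. The dianion of isobutyric acid (2 equiv LiN(i-Pr)2, THF, 0 to 40 °C) should open the epoxide at CH2, and acidic work-up should lactonise the product to (5S)-3,3-dimethyl-5-[(2-methyl-1,3-dithian-2-yl)methyl]oxolan-2-one F8. Reduction with i-Bu2AlH (toluene, −78 °C) should give the lactol (5S)-3,3-dimethyl-5-[(2-methyl-1,3-dithian-2-yl)methyl]oxolan-2-ol F9. Wittig methylenation (Ph3PCH3Br, KOt-Bu, THF, reflux) returns to the route at alcohol 8.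

Further compounds
F1 | step 7 | (5S)-5-(tert-butyldimethylsilyloxy)-3,3-dimethyl-6-(2-methyl-1,3-dithian-2-yl)hexanal | CC1(C[C@@H](O[Si](C)(C)C(C)(C)C)CC(C)(C)CC=O)SCCCS1
F2 | step 7 | tert-butyl{[(5S)-5-(tert-butyldimethylsilyloxy)-3,3-dimethyl-6-(2-methyl-1,3-dithian-2-yl)hex-1-en-1-yl]oxy}dimethylsilane (E/Z mixture) | CC1(C[C@@H](O[Si](C)(C)C(C)(C)C)CC(C)(C)C=CO[Si](C)(C)C(C)(C)C)SCCCS1
F3 | step 7 | (4S)-4,8-bis(tert-butyldimethylsilyloxy)-6,6-dimethyloct-7-en-2-one (E/Z mixture) | CC(=O)C[C@@H](O[Si](C)(C)C(C)(C)C)CC(C)(C)C=CO[Si](C)(C)C(C)(C)C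
F4 | step 7 | (4S)-4-(tert-butyldimethylsilyloxy)-2-hydroxy-2,6,6-trimethylcyclohexane-1-carbaldehyde (epimers at C1 and C2) | CC(C)(C)[Si](C)(C)O[C@@H]1CC(C)(O)C(C=O)C(C)(C)C1
F5 | step 10 | [(4R)-4-(tert-butyldimethylsilyloxy)-2,6,6-trimethylcyclohex-1-en-1-yl]methanol | CC(C)(C)[Si](C)(C)O[C@@H]1CC(C)=C(CO)C(C)(C)C1
F6 | step 10 | 2-({[(4R)-4-(tert-butyldimethylsilyloxy)-2,6,6-trimethylcyclohex-1-en-1-yl]methyl}sulfanyl)-1,3-benzothiazole | CC(C)(C)[Si](C)(C)O[C@@H]1CC(C)=C(CSc2nc3ccccc3s2)C(C)(C)C1
F7 | step 10 | 2-({[(4R)-4-(tert-butyldimethylsilyloxy)-2,6,6-trimethylcyclohex-1-en-1-yl]methyl}sulfonyl)-1,3-benzothiazole | CC(C)(C)[Si](C)(C)O[C@@H]1CC(C)=C(CS(=O)(=O)c2nc3ccccc3s2)C(C)(C)C1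
F8 | step 2 | (5S)-3,3-dimethyl-5-[(2-methyl-1,3-dithian-2-yl)methyl]oxolan-2-one | CC1(C[C@@H]2CC(C)(C)C(=O)O2)SCCCS1
F9 | step 2 | (5S)-3,3-dimethyl-5-[(2-methyl-1,3-dithian-2-yl)methyl]oxolan-2-ol (anomer mixture) | CC1(C[C@@H]2CC(C)(C)C(O)O2)SCCCS1
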